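**Assumption:** quinic acid positions follow the IUPAC rule (O5 is cis to the carboxyl group), so the target is 5-O-(E)-caffeoyl-4-O-malonyl-(−)-quinic acid (4-O-malonylchlorogenic acid).

## Retrosynthetic overview

1. Remove the malonyl ester (O4, installed last) and the caffeoyl ester (O5) to reach tert-butyl quinate; the benzene ring is bought as caffeic acid.
2. The C3 carbinol comes from the ketone of tert-butyl 3-dehydroquinate.
3. The cyclohexane, the only ring made, is opened at C1–C2: intramolecular aldol of the acyclic 2,6-diketo ester (3,7-dideoxy-D-threo-hepto-2,6-diulosonate), unveiled by double ozonolysis.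
4. The threo-diol comes from a hydroxy-directed singlet-oxygen ene reaction of a prenyl carbinol.
5. The C5–C6 bond comes from enantioselective 2-carboxyallylation of prenal (the phosphoenolpyruvate-plus-aldehyde union).

## Route

**Step 1**
Reactants: 1 3-methylbut-2-enal (prenal); 2 tert-butyl 2-(bromomethyl)prop-2-enoate
Product: 6 tert-butyl (4R)-4-hydroxy-6-methyl-2-methylidenehept-5-enoate, via allylindium reagent 3 (not isolated), via allylborane 4 (not isolated), via borinate ester 5 (not isolated)
Conditions: 2, In powder (1.5 equiv), THF, rt; (+)-Ipc2BOMe (B-methoxydiisopinocampheylborane made from (−)-α-pinene, 1.2 equiv), rt; 1, −78 °C; HOCH2CH2NH2 work-up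
Reagents that add atoms: none
Why: Proposed new method: the allylindium from 2 should pass its allyl group to boron (known for allyl bromide itself), and the resulting B-allyldiisopinocampheylborane should add to prenal through the Brown chair transition state on the Re face, setting C4 as R; the closest known reaction is the Brown allylboration, including isoprenylboration of this same aldehyde.

**Step 2**
Reactants: 6
Product: 8 tert-butyl (4R,5R)-4,5-dihydroxy-6-methyl-2-methylidenehept-6-enoate, via allylic hydroperoxide 7 (not isolated)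
Conditions: O2, hν (visible), 5,10,15,20-tetraphenylporphyrin (0.5 mol%), CH2Cl2, −20 °C; then PPh3, 0 °C
Reagents that add atoms: dioxygen, O=O
Why: Schenck ene reaction of singlet oxygen with hydroxy-group directivity: allylic 1,3-strain holds C4–H in the alkene plane and the oxygen is delivered to the face carrying the hydrogen-bonding OH, giving the threo (5R) hydroperoxide with the C6=CH2 alkene (about 9:1 expected), which PPh3 reduces to the diol; the acrylate alkene is too electron-poor to react.

**Step 3**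
Reactants: 8
Product: 10 tert-butyl 3-dehydroquinate [tert-butyl (1R,3R,4S)-1,3,4-trihydroxy-5-oxocyclohexane-1-carboxylate], via diketo ester 9 (not isolated)
Conditions: O3, CH2Cl2/MeOH (4:1), −78 °C; Me2S, −78 °C → rt; concentrate; Et3N (0.2 equiv), THF, 0 °C → rt
Reagents that add atoms: ozone, [O-][O+]=O
Why: Proposed new method: ozonolysis of both 1,1-disubstituted alkenes unveils the methyl ketone and the α-keto ester of 9, and the amine-promoted intramolecular aldol addition of the C7 enolate onto the C2 keto ester (the only closure that gives an unstrained ring) should pass through a chair with both hydroxyls and the ester equatorial, so the new tertiary carbinol has OH axial (1R) as in natural 3-dehydroquinate; the closest known reaction is the spontaneous cyclisation of the ring-opened dehydroquinate synthase intermediate, 3,7-dideoxy-D-threo-hepto-2,6-diulosonate, to 3-dehydroquinate in neutral water.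

**Step 4**
Reactants: 10
Product: 11 tert-butyl (−)-quinate [tert-butyl (1S,3R,4S,5R)-1,3,4,5-tetrahydroxycyclohexane-1-carboxylate]
Conditions: LiBH(sBu)3 (4.5 equiv), THF, −78 °C; MeOH, H2O
Reagents that add atoms: none
Why: Substrate-controlled ketone reduction with a bulky hydride, which attacks the cyclohexanone equatorially, away from the syn-axial C1–OH, to give the axial 3-OH cis to O4 (3R); the hindered tert-butyl ester is not reduced at −78 °C.

**Step 5**
Reactants: 11
Product: 12 tert-butyl 3,4-O-isopropylidenequinate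
Conditions: 2,2-dimethoxypropane, camphor-10-sulfonic acid (5 mol%), acetone, rt
Reagents that add atoms: 2,2-dimethoxypropane, COC(C)(C)OC
Why: Acid-catalysed transketalisation, in which the dioxolane forms only on the cis-3,4-diol (not on the trans-4,5-diol or the tertiary 1-OH), leaving O5 as the single free secondary hydroxyl.

**Step 6**
Reactants: 13 (E)-caffeic acid
Product: 15 (E)-3-[3,4-bis(tert-butyldimethylsilyloxy)phenyl]prop-2-enoic acid, via tris-silylated caffeate 14 (not isolated)
Conditions: TBSCl (3.3 equiv), imidazole, DMF, rt; then AcOH/THF/H2O, rt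
Reagents that add atoms: tert-butyldimethylsilyl chloride, CC(C)(C)[Si](C)(C)Cl
Why: Silylation of both phenols and the acid followed by selective hydrolysis of the far more labile silyl ester; the E alkene is untouched and no stereocentre is involved.

**Step 7**
Reactants: 15; 12
Product: 17 tert-butyl 5-O-[(E)-3,4-bis(tert-butyldimethylsilyloxy)cinnamoyl]-3,4-O-isopropylidenequinate, via acid chloride 16 (not isolated)
Conditions: 15, 1-chloro-N,N,2-trimethylprop-1-en-1-amine, CH2Cl2, 0 °C; then 12, pyridine, 4-(dimethylamino)pyridine (0.2 equiv), CH2Cl2, 0 °C → rt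
Reagents that add atoms: none
Why: Acid chloride esterification with nucleophilic catalysis at the only secondary hydroxyl (O5), the tertiary 1-OH being unreactive; the C5–O bond is not broken, so configuration is retained.

**Step 8**
Reactants: 17
Product: 18 tert-butyl 5-O-[(E)-3,4-bis(tert-butyldimethylsilyloxy)cinnamoyl]quinate
Conditions: AcOH/H2O (4:1), 45 °C
Reagents that add atoms: none
Why: Acid-catalysed acetal hydrolysis of the cis-fused dioxolane under conditions that leave aryl silyl ethers, the tert-butyl ester and the cinnamate intact, and under which acyl migration is slow.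

**Step 9**
Reactants: 18; 19 3-tert-butoxy-3-oxopropanoic acid (mono-tert-butyl malonate)
Product: 22 tert-butyl 5-O-[(E)-3,4-bis(tert-butyldimethylsilyloxy)cinnamoyl]-4-O-(3-tert-butoxy-3-oxopropanoyl)quinate, via tert-butyl malonyl chloride 20 (not isolated), via 3,4-O-dibutylstannylene acetal 21 (not isolated)
Conditions: 18, Bu2Sn(OMe)2 (1.05 equiv), toluene, rt, evaporate; then 20 (from 19, 1-chloro-N,N,2-trimethylprop-1-en-1-amine, CH2Cl2, 0 °C), toluene, −10 °C
Reagents that add atoms: none
Why: Stannylene acetal-mediated regioselective acylation: the five-membered tin acetal forms on the cis-3,4-diol and its equatorial O4 attacks the acid chloride without added base (so no ketene forms), leaving the axial 3-OH free; no stereocentre is touched.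

**Step 10**
Reactants: 22
Product: 23 5-O-(E)-caffeoyl-4-O-malonyl-(−)-quinic acid (target)
Conditions: TFA/H2O (9:1), 0 °C → rt; evaporate; C18 chromatography (H2O/MeCN, 0.1% HCO2H)
Reagents that add atoms: none
Why: Global acidolysis: both tert-butyl esters leave as isobutene (E1) and both aryl silyl ethers are hydrolysed by aqueous TFA, while the two secondary esters, the E alkene and all four stereocentres are untouched (O5 is acylated, so no lactone can form).

## Compound list

1 | 3-methylbut-2-enal (prenal) | CC(C)=CC=O | starting material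
2 | tert-butyl 2-(bromomethyl)prop-2-enoate | C=C(CBr)C(=O)OC(C)(C)C | starting material
3 | allylindium sesquibromide from 2, drawn as its RInBr2 component | C=C(C[In](Br)Br)C(=O)OC(C)(C)C | intermediate
4 | tert-butyl 2-[(diisopinocampheylboranyl)methyl]prop-2-enoate, Ipc groups from (−)-α-pinene | C=C(CB([C@H]1C[C@H]2C[C@@H]([C@@H]1C)C2(C)C)[C@H]1C[C@H]2C[C@@H]([C@@H]1C)C2(C)C)C(=O)OC(C)(C)C | intermediate
5 | O-diisopinocampheylborinate of 6 | CC(C)=C[C@H](OB([C@H]1C[C@H]2C[C@@H]([C@@H]1C)C2(C)C)[C@H]1C[C@H]2C[C@@H]([C@@H]1C)C2(C)C)CC(=C)C(=O)OC(C)(C)C | intermediate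
6 | tert-butyl (4R)-4-hydroxy-6-methyl-2-methylidenehept-5-enoate | CC(C)=C[C@H](O)CC(=C)C(=O)OC(C)(C)C | intermediate
7 | tert-butyl (4R,5R)-5-hydroperoxy-4-hydroxy-6-methyl-2-methylidenehept-6-enoate | CC(=C)[C@@H](OO)[C@H](O)CC(=C)C(=O)OC(C)(C)C | intermediate
8 | tert-butyl (4R,5R)-4,5-dihydroxy-6-methyl-2-methylidenehept-6-enoate (threo) | CC(=C)[C@@H](O)[C@H](O)CC(=C)C(=O)OC(C)(C)C | intermediate
9 | tert-butyl (4R,5S)-4,5-dihydroxy-2,6-dioxoheptanoate | CC(=O)[C@@H](O)[C@H](O)CC(=O)C(=O)OC(C)(C)C | intermediate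
10 | tert-butyl 3-dehydroquinate, tert-butyl (1R,3R,4S)-1,3,4-trihydroxy-5-oxocyclohexane-1-carboxylate | O[C@@H]1C(=O)C[C@@](O)(C(=O)OC(C)(C)C)C[C@H]1O | intermediate
11 | tert-butyl (−)-quinate, tert-butyl (1S,3R,4S,5R)-1,3,4,5-tetrahydroxycyclohexane-1-carboxylate | O[C@@H]1[C@H](O)C[C@@](O)(C(=O)OC(C)(C)C)C[C@H]1O | intermediate
12 | tert-butyl 3,4-O-isopropylidenequinate | CC1(C)O[C@@H]2[C@H](O1)C[C@@](O)(C(=O)OC(C)(C)C)C[C@H]2O | intermediate
13 | (E)-caffeic acid | O=C(O)/C=C/c1ccc(O)c(O)c1 | starting material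
14 | tert-butyldimethylsilyl (E)-3-[3,4-bis(tert-butyldimethylsilyloxy)phenyl]prop-2-enoate | CC(C)(C)[Si](C)(C)OC(=O)/C=C/c1ccc(O[Si](C)(C)C(C)(C)C)c(O[Si](C)(C)C(C)(C)C)c1 | intermediate
15 | (E)-3-[3,4-bis(tert-butyldimethylsilyloxy)phenyl]prop-2-enoic acid | O=C(O)/C=C/c1ccc(O[Si](C)(C)C(C)(C)C)c(O[Si](C)(C)C(C)(C)C)c1 | intermediate
16 | (E)-3-[3,4-bis(tert-butyldimethylsilyloxy)phenyl]prop-2-enoyl chloride | O=C(Cl)/C=C/c1ccc(O[Si](C)(C)C(C)(C)C)c(O[Si](C)(C)C(C)(C)C)c1 | intermediate
17 | tert-butyl 5-O-[(E)-3,4-bis(tert-butyldimethylsilyloxy)cinnamoyl]-3,4-O-isopropylidenequinate | CC1(C)O[C@@H]2[C@H](O1)C[C@@](O)(C(=O)OC(C)(C)C)C[C@H]2OC(=O)/C=C/c1ccc(O[Si](C)(C)C(C)(C)C)c(O[Si](C)(C)C(C)(C)C)c1 | intermediate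
18 | tert-butyl 5-O-[(E)-3,4-bis(tert-butyldimethylsilyloxy)cinnamoyl]quinate | O[C@@H]1[C@H](O)C[C@@](O)(C(=O)OC(C)(C)C)C[C@H]1OC(=O)/C=C/c1ccc(O[Si](C)(C)C(C)(C)C)c(O[Si](C)(C)C(C)(C)C)c1 | intermediate
19 | 3-tert-butoxy-3-oxopropanoic acid (mono-tert-butyl malonate) | CC(C)(C)OC(=O)CC(=O)O | starting material
20 | tert-butyl 3-chloro-3-oxopropanoate (tert-butyl malonyl chloride) | CC(C)(C)OC(=O)CC(=O)Cl | intermediate
21 | 3,4-O-dibutylstannylene acetal of 18 | CCCC[Sn]1(CCCC)O[C@@H]2[C@H](O1)C[C@@](O)(C(=O)OC(C)(C)C)C[C@H]2OC(=O)/C=C/c1ccc(O[Si](C)(C)C(C)(C)C)c(O[Si](C)(C)C(C)(C)C)c1 | intermediate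
22 | tert-butyl 5-O-[(E)-3,4-bis(tert-butyldimethylsilyloxy)cinnamoyl]-4-O-(3-tert-butoxy-3-oxopropanoyl)quinate | CC(C)(C)OC(=O)CC(=O)O[C@@H]1[C@H](O)C[C@@](O)(C(=O)OC(C)(C)C)C[C@H]1OC(=O)/C=C/c1ccc(O[Si](C)(C)C(C)(C)C)c(O[Si](C)(C)C(C)(C)C)c1 | intermediate
23 | 5-O-(E)-caffeoyl-4-O-malonyl-(−)-quinic acid | O=C(O)CC(=O)O[C@@H]1[C@H](O)C[C@@](O)(C(=O)O)C[C@H]1OC(=O)/C=C/c1ccc(O)c(O)c1 | target

## Step count and risks

Total steps: 10. Longest linear sequence: 9 (steps 1–5 and 7–10; step 6 is the side branch).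

**Step 1** is the most likely to fail, because an ester-bearing allyl group has not been carried through the indium-to-boron transfer, and low ee here propagates to every later centre. The fallback sets the carbinol by reagent-controlled ketone reduction instead. From 1 and 2, an indium Barbier reaction (In, THF/H2O, rt) gives racemic tert-butyl 4-hydroxy-6-methyl-2-methylidenehept-5-enoate F1. Dess–Martin periodinane (NaHCO3, CH2Cl2, 0 °C) gives tert-butyl 6-methyl-2-methylidene-4-oxohept-5-enoate F2, which must be kept cold and neutral to avoid alkene migration into conjugation. Corey–Bakshi–Shibata reduction with (S)-1-methyl-3,3-diphenyltetrahydro-1H,3H-pyrrolo[1,2-c][1,3,2]oxazaborole (0.2 equiv) and catecholborane in toluene at −78 °C, with the alkenyl group acting as the large substituent, returns to the route at 6.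

**Step 3** is the second risk: the unprotected diketo ester may sit as hemiketals, react with the formaldehyde released, or eliminate under base. The fallback cyclises a protected substrate by enamine catalysis. From 8, 2,2-dimethoxypropane with pyridinium p-toluenesulfonate gives the trans-acetonide tert-butyl 2-{[(4R,5R)-2,2-dimethyl-5-(prop-1-en-2-yl)-1,3-dioxolan-4-yl]methyl}prop-2-enoate F3. Ozonolysis (O3, then Me2S) gives tert-butyl 3-[(4R,5S)-5-acetyl-2,2-dimethyl-1,3-dioxolan-4-yl]-2-oxopropanoate F4, which can be purified free of formaldehyde. Pyrrolidine/AcOH (0.3 equiv each, CH2Cl2, rt) forms the enamine on the methyl side and closes the same C1–C2 bond to tert-butyl 4,5-O-isopropylidene-3-dehydroquinate F5. AcOH/H2O (4:1, 40 °C) removes the strained trans-acetonide and returns to the route at 10.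

**Step 9** is the third risk: O4 versus O3 selectivity, 5→4 acyl migration on the tin alkoxide, and the instability of 20. The fallback blocks O3 instead of relying on activation of O4. From 18, tBu2Si(OTf)2 with 2,6-lutidine (CH2Cl2, 0 °C) bridges the cis-diaxial 1- and 3-hydroxyls to give tert-butyl 5-O-[(E)-3,4-bis(tert-butyldimethylsilyloxy)cinnamoyl]-1,3-O-(di-tert-butylsilanediyl)quinate F6. The single remaining hydroxyl (O4) is esterified with 19, N,N'-diisopropylcarbodiimide and 4-(dimethylamino)pyridine (5 mol%) at 0 °C to give the 4-O-(3-tert-butoxy-3-oxopropanoyl) derivative F7. HF·pyridine (THF, 0 °C) followed by TFA/H2O (9:1) removes all silicon groups and both tert-butyl esters and returns to the route at 23.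

## Further compounds

F1 | step 1 | racemic tert-butyl 4-hydroxy-6-methyl-2-methylidenehept-5-enoate | CC(C)=CC(O)CC(=C)C(=O)OC(C)(C)C
F2 | step 1 | tert-butyl 6-methyl-2-methylidene-4-oxohept-5-enoate | CC(C)=CC(=O)CC(=C)C(=O)OC(C)(C)C
F3 | step 3 | tert-butyl 2-{[(4R,5R)-2,2-dimethyl-5-(prop-1-en-2-yl)-1,3-dioxolan-4-yl]methyl}prop-2-enoate | CC(=C)[C@H]1OC(C)(C)O[C@@H]1CC(=C)C(=O)OC(C)(C)C
F4 | step 3 | tert-butyl 3-[(4R,5S)-5-acetyl-2,2-dimethyl-1,3-dioxolan-4-yl]-2-oxopropanoate | CC(=O)[C@H]1OC(C)(C)O[C@@H]1CC(=O)C(=O)OC(C)(C)C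
F5 | step 3 | tert-butyl 4,5-O-isopropylidene-3-dehydroquinate | CC1(C)O[C@@H]2C(=O)C[C@@](O)(C(=O)OC(C)(C)C)C[C@H]2O1
F6 | step 9 | tert-butyl 5-O-[(E)-3,4-bis(tert-butyldimethylsilyloxy)cinnamoyl]-1,3-O-(di-tert-butylsilanediyl)quinate | O[C@@H]1[C@H]2C[C@@](O[Si](C(C)(C)C)(C(C)(C)C)O2)(C(=O)OC(C)(C)C)C[C@H]1OC(=O)/C=C/c1ccc(O[Si](C)(C)C(C)(C)C)c(O[Si](C)(C)C(C)(C)C)c1
F7 | step 9 | tert-butyl 5-O-[(E)-3,4-bis(tert-butyldimethylsilyloxy)cinnamoyl]-4-O-(3-tert-butoxy-3-oxopropanoyl)-1,3-O-(di-tert-butylsilanediyl)quinate | CC(C)(C)OC(=O)CC(=O)O[C@@H]1[C@H]2C[C@@](O[Si](C(C)(C)C)(C(C)(C)C)O2)(C(=O)OC(C)(C)C)C[C@H]1OC(=O)/C=C/c1ccc(O[Si](C)(C)C(C)(C)C)c(O[Si](C)(C)C(C)(C)C)c1
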